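**Plan**
- Retrosynthesis cuts, in this order: the enone Cα=Cβ bond (aldol condensation) and the C6–CHO bond (formylation); the C4–O bond of a (3S,4S)-3,4-epoxychroman (hydride) and the epoxide itself (asymmetric epoxidation of a 2,2-dimethyl-2H-chromene); then C2–C3 and C4–C4a of the chromene together, which leaves catechol acetonide and ethyl vinyl ether.
- Enabling feature: O1 and the C8 hydroxyl are the two oxygens of a catechol and C2 carries two methyl groups, so O1–C2(Me)2 is a ring-opened catechol acetone ketal. The dihydropyran ring is a 1,3-benzodioxole into which C3–C4 has been inserted between the ketal carbon and the ortho carbon C4a.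
- Forward: the pyran ring arises first (step 1), then the C3 oxygen (steps 3–4), then the C6 formyl group (step 6); the side chain with the resorcinol ring is joined last (step 8).
- Stereochemistry: C3 is set by reagent control in the Mn(salen) epoxidation of the cis alkene and kept because hydride opens only the C4–O bond. The E alkene follows from thermodynamic control in the condensation.

Key step: step 1

Remark: the sense of induction in step 3 is taken to be the one established for 2,2-dimethyl-2H-chromenes, (S,S)-catalyst giving the (3S,4S)-epoxide; should the 8-acyloxy group reverse it, the (R,R)-catalyst would be used.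

**Step 1**
Reactants: 1 2,2-dimethyl-1,3-benzodioxole; 2 ethyl vinyl ether
Product: 5 2,2-dimethyl-2H-chromen-8-ol, via ring-opened chloro ether 3 (not isolated), via 4-ethoxychromanol 4 (not isolated)
Conditions: BCl3 (1.0 equiv), CH2Cl2, −78 °C; then 2 (slow addition), −78 to −20 °C; H2O; crude, TsOH·H2O (cat.), PhMe, 80 °C
Reagents that add atoms: none
Why: Proposed new method: BCl3, known to open 1,3-benzodioxoles to an aryloxydichloroborane and an α-chloroalkyl aryl ether, should ionise the ketal of 1 to the aryl oxocarbenium ion ArO+=CMe2 (3), whose carbon is attacked by the nucleophilic CH2 terminus of 2 (C2–C3 bond), and the ethoxycarbenium ion so formed at C4 is trapped at once by the ring carbon ortho to the ether oxygen (C4–C4a bond), a stepwise cationic formal [4+2] of the 2-oxonia-diene C4a=C8a–O1+=C2 with the enol ether. The closest known reaction types are the Lewis-acid oxa-Povarov reaction of aryl oxocarbenium ions with alkenes and the addition of α-halo ethers to vinyl ethers; new is the catechol ketal as oxocarbenium source, so that the ketal carbon becomes C2 and the released oxygen becomes the C8 hydroxyl. The dihydropyran ring closes by a 6-exo-trig Friedel–Crafts attack of the arene on the C4 oxocarbenium carbon. The only new stereocentre, C4 bearing OEt, is formed without control and is erased when TsOH expels ethanol from 4 to give the C3=C4 alkene of 5. The step needs regiocontrol and chemoselectivity: the mirror symmetry of 1 makes both C–O cleavages equivalent, the enol-ether polarity puts the temporary oxygen on C4 and not on C3, the boron-capped phenoxide cannot re-close or attack C4, and pre-forming 3 at −78 °C before slow addition of 2 should hold back oligomerisation of the vinyl ether.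

**Step 2**
Reactants: 5 2,2-dimethyl-2H-chromen-8-ol
Product: 6 2,2-dimethyl-2H-chromen-8-yl pivalate
Conditions: Piv2O, DMAP (cat.), pyridine, 40 °C
Reagents that add atoms: pivalic anhydride, CC(C)(C)C(=O)OC(=O)C(C)(C)C
Why: DMAP-catalysed O-acylation of the phenol should give a hindered ester that shields the phenol from the oxidant of step 3 and withstands buffered hypochlorite.

**Step 3**
Reactants: 6 2,2-dimethyl-2H-chromen-8-yl pivalate
Product: 7 (3S,4S)-3,4-epoxy-2,2-dimethylchroman-8-yl pivalate
Conditions: (S,S)-N,N′-bis(3,5-di-tert-butylsalicylidene)-1,2-cyclohexanediaminomanganese(III) chloride (cat.), 4-phenylpyridine N-oxide (cat.), aq. NaOCl (pH 11.3), CH2Cl2, 0 °C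
Reagents that add atoms: sodium hypochlorite, [Na+].[O-]Cl
Why: Jacobsen–Katsuki epoxidation of a 2,2-dimethyl-2H-chromene, a privileged cis-alkene class for this catalyst, in which side-on approach of the alkene to the oxo-manganese species of the (S,S)-ligand should deliver oxygen to the face that gives the (3S,4S)-epoxide and so set C3 by reagent control.

**Step 4**
Reactants: 7 (3S,4S)-3,4-epoxy-2,2-dimethylchroman-8-yl pivalate
Product: 8 (S)-2,2-dimethylchromane-3,8-diol
Conditions: LiAlH4, THF, 0 °C to rt; aq. work-up
Reagents that add atoms: none
Why: Regioselective SN2 hydride opening of the epoxide at benzylic C4 (C3 is neopentyl-like next to quaternary C2) should leave the C3–O bond and its configuration untouched and reduce the pivalate off in the same step, with no cationic intermediate that could rearrange to the 3-ketone.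

**Step 5**
Reactants: 8 (S)-2,2-dimethylchromane-3,8-diol
Product: 9 (S)-2,2-dimethylchromane-3,8-diyl diacetate
Conditions: Ac2O, DMAP (cat.), pyridine, rt
Reagents that add atoms: acetic anhydride, CC(=O)OC(C)=O
Why: Double O-acylation should turn O8 into a weak donor, so that O1 alone directs step 6, and keep the secondary alcohol away from TiCl4.

**Step 6**
Reactants: 9 (S)-2,2-dimethylchromane-3,8-diyl diacetate
Product: 10 (S)-6-formyl-2,2-dimethylchromane-3,8-diyl diacetate
Conditions: Cl2CHOMe, TiCl4, CH2Cl2, −20 to 0 °C; then H2O
Reagents that add atoms: dichloromethyl methyl ether, COC(Cl)Cl; water, O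
Why: Rieche formylation should occur para to the ether oxygen O1 at C6, because O1 is the strongest donor, its ortho position is the ring-fusion carbon C4a, and C5 and C7 are activated only by the acetoxy and alkyl groups.

**Step 7**
Reactants: 11 1-(2,4-dihydroxyphenyl)ethan-1-one
Product: 12 1-[2-hydroxy-4-(methoxymethoxy)phenyl]ethan-1-one
Conditions: MOMCl (1.1 equiv), K2CO3, acetone, rt
Reagents that add atoms: chloromethyl methyl ether, COCCl
Why: Williamson-type O-alkylation should take place only at the more acidic 4-hydroxyl, since the 2-hydroxyl is held in a hydrogen bond to the ketone.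

**Step 8**
Reactants: 10 (S)-6-formyl-2,2-dimethylchromane-3,8-diyl diacetate; 12 1-[2-hydroxy-4-(methoxymethoxy)phenyl]ethan-1-one
Product: 13 (S,E)-3-(3,8-dihydroxy-2,2-dimethylchroman-6-yl)-1-[2-hydroxy-4-(methoxymethoxy)phenyl]prop-2-en-1-one
Conditions: KOH (aq., excess), EtOH, rt
Reagents that add atoms: none
Why: Claisen–Schmidt condensation (crossed aldol, then E1cB loss of water) should give the conjugated E enone under thermodynamic control while both acetates are saponified, and the non-enolisable C3 carbinol centre is not touched.

**Step 9**
Reactants: 13 (S,E)-3-(3,8-dihydroxy-2,2-dimethylchroman-6-yl)-1-[2-hydroxy-4-(methoxymethoxy)phenyl]prop-2-en-1-one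
Product: 14 (S,E)-1-(2,4-dihydroxyphenyl)-3-(3,8-dihydroxy-2,2-dimethylchroman-6-yl)prop-2-en-1-one
Conditions: HCl (3 M aq.), MeOH, 40 °C
Reagents that add atoms: none
Why: Acid-catalysed transacetalisation of the methoxymethyl ether to methanol should free the last phenol under conditions mild enough to leave the chalcone and the tertiary aryl ether intact.

**Compound list**
1 | 2,2-dimethyl-1,3-benzodioxole | CC1(C)Oc2ccccc2O1 | starting material
2 | ethyl vinyl ether | C=COCC | starting material
3 | dichloro{2-[(2-chloropropan-2-yl)oxy]phenoxy}borane (ring-opened chloro ether, ion pair with the aryl oxocarbenium ion) | CC(C)(Cl)Oc1ccccc1OB(Cl)Cl | intermediate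
4 | rac-4-ethoxy-2,2-dimethylchroman-8-ol | CCOC1CC(C)(C)Oc2c(O)cccc12 | intermediate
5 | 2,2-dimethyl-2H-chromen-8-ol | CC1(C)C=Cc2cccc(O)c2O1 | intermediate
6 | 2,2-dimethyl-2H-chromen-8-yl pivalate | CC1(C)C=Cc2cccc(OC(=O)C(C)(C)C)c2O1 | intermediate
7 | (3S,4S)-3,4-epoxy-2,2-dimethylchroman-8-yl pivalate | CC1(C)Oc2c(OC(=O)C(C)(C)C)cccc2[C@@H]3O[C@H]13 | intermediate
8 | (S)-2,2-dimethylchromane-3,8-diol | CC1(C)Oc2c(O)cccc2C[C@@H]1O | intermediate
9 | (S)-2,2-dimethylchromane-3,8-diyl diacetate | CC1(C)Oc2c(OC(C)=O)cccc2C[C@@H]1OC(C)=O | intermediate
10 | (S)-6-formyl-2,2-dimethylchromane-3,8-diyl diacetate | CC1(C)Oc2c(OC(C)=O)cc(C=O)cc2C[C@@H]1OC(C)=O | intermediate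
11 | 1-(2,4-dihydroxyphenyl)ethan-1-one | CC(=O)c1ccc(O)cc1O | starting material
12 | 1-[2-hydroxy-4-(methoxymethoxy)phenyl]ethan-1-one | CC(=O)c1ccc(OCOC)cc1O | intermediate
13 | (S,E)-3-(3,8-dihydroxy-2,2-dimethylchroman-6-yl)-1-[2-hydroxy-4-(methoxymethoxy)phenyl]prop-2-en-1-one | CC1(C)Oc2c(O)cc(/C=C/C(=O)c3ccc(OCOC)cc3O)cc2C[C@@H]1O | intermediate
14 | (S,E)-1-(2,4-dihydroxyphenyl)-3-(3,8-dihydroxy-2,2-dimethylchroman-6-yl)prop-2-en-1-one | CC1(C)Oc2c(O)cc(/C=C/C(=O)c3ccc(O)cc3O)cc2C[C@@H]1O | target

**Step count and risks**
Total steps: 9. Longest linear sequence: 8 (steps 1–6, 8, 9 from compound 1).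

Steps most likely to fail:

1. Step 1 (proposed new method). The ionised ketal may lose its ketal carbon altogether (full cleavage to the catechol boronate), the vinyl ether may oligomerise faster than it is captured, or the Friedel–Crafts closure may lag behind. The fallback sets out from 1 and returns at 5. Compound 1 is lithiated ortho to oxygen (n-BuLi, TMEDA, THF, 0 °C) and the aryllithium is added to 3-methylbut-2-enal to give 1-(2,2-dimethyl-1,3-benzodioxol-4-yl)-3-methylbut-2-en-1-ol F1. Aqueous acid (TFA–H2O or 2 M HCl–THF) should cleave the ketal to 3-(1-hydroxy-3-methylbut-2-en-1-yl)benzene-1,2-diol F2, which on warming should lose water to the ortho-quinone methide and close by oxa-6π electrocyclisation to 5. In this variant the gem-dimethyl carbon comes from the enal and the ketal only protects and directs.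

2. Step 6. Regiocontrol may be lost (attack ortho or para to the acetoxy group), or the Lewis acid may open the tertiary aryl ether or strip an acetate. The fallback sets out from 9 and returns at 10. Bromination with NBS in MeCN, without Lewis acid and para to the ether oxygen, should give (S)-6-bromo-2,2-dimethylchromane-3,8-diyl diacetate F3. Pd-catalysed reductive carbonylation (Pd(OAc)2, di(1-adamantyl)-n-butylphosphine, CO/H2, TMEDA, PhMe, 100 °C) should then convert the bromide into aldehyde 10.

3. Step 9. The 2′-hydroxychalcone may close to the flavanone under acid, or acetal cleavage may stall. The fallback sets out from 10 (with 11) and returns at 14. Aldehyde 10 is condensed directly with unprotected 11 (large excess of aq. KOH, EtOH, rt, long reaction time, then acidification), so that no acetal has to be removed. The slower reaction of the doubly deprotonated ketone is accepted, and no new compound arises (F0).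

**Further compounds**
F1 | step 1 | 1-(2,2-dimethyl-1,3-benzodioxol-4-yl)-3-methylbut-2-en-1-ol | CC(C)=CC(O)c1cccc2OC(C)(C)Oc12
F2 | step 1 | 3-(1-hydroxy-3-methylbut-2-en-1-yl)benzene-1,2-diol | CC(C)=CC(O)c1cccc(O)c1O
F3 | step 6 | (S)-6-bromo-2,2-dimethylchromane-3,8-diyl diacetate | CC1(C)Oc2c(OC(C)=O)cc(Br)cc2C[C@@H]1OC(C)=O
F0 | step 9 | none | none
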